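**Plan**

Locants follow the heavy atoms of the target SMILES, carbonyl oxygens uncounted (C1 methyl … O24).
Retrosynthesis: cut C8=C9 (acylation and dehydration; lactone 27 supplies C9–C17), then O24–C23 (macrolactone), take O20 out of the γ-lactone (giving cyclobutanone 15), cut C21–C22 (alkylation), the four-membered ring (ketene plus alkene 8) and C5–C6 (allyl addition).
Forward: cyclobutanone by [2+2], γ-lactone by oxygen insertion, ten-membered lactone by lactonisation, union with the separately made pyrano-lactone 27, alkylidene tetrahydrofuran by dehydration with the C5 ketone unmasked last.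
Stereochemistry: C2 and C13 from (R)-γ-valerolactone; C7 by enantiotopic deprotonation with a chiral lithium amide; C21 by trans alkylation, kept with retention in the insertion; C17 by Noyori transfer hydrogenation; C11 by cis oxypalladation–lactonisation; C8=C9 geometry by thermodynamic control.
Enabling feature: the γ-butyrolactone ring C7–C8–C19–O20–C21, trans at C7/C21, is the cyclobutanone ring C7–C8–C19–C21 plus the single atom O20, and C21 is α to that ketone.

Key step: step 9

Assumption: lithium bis[(S)-1-phenylethyl]amide is taken to deprotonate the ring methylene that becomes C21, by analogy with its behaviour towards 4-substituted cyclohexanones and 3-substituted cyclobutanones; if the sense proved opposite, the (R,R)-amide would be used with no other change.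

**Route**

Step 1
Reactants: 1 (R)-γ-valerolactone
Product: 2 (4R)-4-(benzyloxy)pentanoic acid
Conditions: KOH (powder), BnBr, toluene, reflux; then H2O, aqueous phase acidified with HCl
Reagents that add atoms: benzyl bromide, BrCc1ccccc1; potassium hydroxide, [K+].[OH-]
Why: Hydroxide opens the lactone and the secondary alkoxide is benzylated (Williamson ether synthesis, any benzyl ester being saponified again by the excess base); no bond to C2 is broken, so the (R) centre is kept.

Step 2
Reactants: 2 (4R)-4-(benzyloxy)pentanoic acid
Product: 4 (4R)-4-(benzyloxy)-N-methoxy-N-methylpentanamide, via acyl imidazolide 3 (not isolated)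
Conditions: CDI, CH2Cl2, rt; then MeNH(OMe)·HCl, rt
Reagents that add atoms: N,O-dimethylhydroxylamine hydrochloride, CNOC.Cl; 1,1'-carbonyldiimidazole, O=C(n1ccnc1)n1ccnc1 (its imidazole stays only in 3)
Why: Acyl-imidazole activation and aminolysis (CDI amidation) give the Weinreb amide under near-neutral conditions that cannot affect C2 or the benzyl ether.

Step 3
Reactants: 4 (4R)-4-(benzyloxy)-N-methoxy-N-methylpentanamide; 5 allylmagnesium bromide
Product: 7 (7R)-7-(benzyloxy)oct-1-en-4-one, via magnesium chelate 6 (not isolated)
Conditions: THF, −78 °C; quench with cold 1 M HCl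
Reagents that add atoms: none
Why: Weinreb ketone synthesis: the N-methoxy chelate 6 resists a second addition, and the cold acidic quench releases the β,γ-unsaturated ketone (C5–C6 bond formed) before it can move into conjugation.

Step 4
Reactants: 7 (7R)-7-(benzyloxy)oct-1-en-4-one
Product: 8 2-allyl-2-[(3R)-3-(benzyloxy)butyl]-1,3-dioxolane
Conditions: (TMSOCH2)2, TMSOTf (cat.), CH2Cl2, −78 °C; pyridine quench
Reagents that add atoms: 1,2-bis(trimethylsilyloxy)ethane, C[Si](C)(C)OCCO[Si](C)(C)C
Why: Noyori ketalisation (silylated diol, catalytic TMSOTf, low temperature) masks C5 without acid-mediated migration of the terminal double bond or loss of the benzyl ether.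

Step 5
Reactants: 8 2-allyl-2-[(3R)-3-(benzyloxy)butyl]-1,3-dioxolane; 9 trichloroacetyl chloride
Product: 10 2,2-dichloro-3-substituted cyclobutanone (both configurations at the ring CH)
Conditions: Zn–Cu couple, Et2O/DME, rt, slow addition of 9
Reagents that add atoms: none
Why: Zinc dechlorinates 9 to dichloroketene, which undergoes the thermal ketene–alkene [2+2] cycloaddition; the alkene CH2 bonds to the ketene carbonyl carbon, so the side chain sits next to CCl2, DME ties up ZnCl2 to spare the dioxolane, and the uncontrolled ring centre loses its stereogenicity in step 6.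

Step 6
Reactants: 10 2,2-dichloro-3-substituted cyclobutanone
Product: 11 3-({2-[(3R)-3-(benzyloxy)butyl]-1,3-dioxolan-2-yl}methyl)cyclobutan-1-one
Conditions: Zn dust, NH4Cl, MeOH, rt
Reagents that add atoms: none
Why: Zinc reduces both C–Cl bonds of the α,α-dichloroketone (reductive dehalogenation via the zinc enolate) under buffered conditions that keep the dioxolane, and both epimers of 10 converge on one ketone whose ring carbon C7 is prochiral.

Step 7
Reactants: 11 3-({2-[(3R)-3-(benzyloxy)butyl]-1,3-dioxolan-2-yl}methyl)cyclobutan-1-one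
Product: 12 trimethylsilyl enol ether of 11 (C7 configured as in the target)
Conditions: (S,S)-bis(1-phenylethyl)amine, n-BuLi, THF; TMSCl, then 11, −100 °C (internal quench); non-aqueous work-up
Reagents that add atoms: chlorotrimethylsilane, C[Si](C)(C)Cl
Why: Enantiotopic-group-selective deprotonation by the C2-symmetric lithium amide with in situ silylation (Simpkins-type asymmetric deprotonation, precedented for 3-substituted cyclobutanones) picks one of the two α-methylenes and so sets C7 under reagent control, the remote C2 centre having no influence.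

Step 8
Reactants: 12 trimethylsilyl enol ether of 11; 13 benzyl bromoacetate
Product: 15 trans-2,3-disubstituted cyclobutanone benzyl ester (C7 and C21 as in the target), via lithium enolate 14 (not isolated)
Conditions: MeLi (1.0 equiv), THF, 0 °C; then 13, DMPU, −78 → −30 °C
Reagents that add atoms: methyllithium, [Li]C (its lithium stays only in 14)
Why: Methyllithium cleaves the O–Si bond to the regiodefined lithium enolate (House procedure), which is alkylated by the activated bromide (SN2) on the ring face opposite the C7 side chain, setting C21 trans to C7; the centre is α to the ketone, so any cis isomer can be equilibrated to the more stable trans isomer with mild base.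

Step 9
Reactants: 15 trans-2,3-disubstituted cyclobutanone benzyl ester
Product: 17 benzyl 2-[(2S,3R)-3-({2-[(3R)-3-(benzyloxy)butyl]-1,3-dioxolan-2-yl}methyl)-5-oxooxolan-2-yl]acetate, via Criegee adduct 16 (not isolated)
Conditions: mCPBA, NaHCO3, CH2Cl2, 0 °C → rt
Reagents that add atoms: 3-chloroperoxybenzoic acid, O=C(OO)c1cccc(Cl)c1 (one oxygen stays in 17; the whole reagent is held in 16)
Why: The peracid adds to the strained C19 carbonyl to give the tetrahedral adduct 16, in which the C19–C21 bond antiperiplanar to the O–O bond shifts to the proximal peroxide oxygen as 3-chlorobenzoate leaves, so that O20 is inserted between C19 and C21 (Baeyer–Villiger oxidation). The closest known reaction type is the peracid oxidation of 2-substituted and 2,3-disubstituted cyclobutanones to γ-butyrolactones with migration of the more substituted α-carbon. The lactone ring C7–C8–C19–O20–C21 arises by one-atom enlargement of the four-membered ring, not by a cyclisation, and the release of ring strain makes this ketone react far faster than any other group present. No stereocentre is created: C21 migrates with retention and C7 is not touched, so the trans relationship set in step 8 becomes the trans C7/C21 relationship of the lactone. The selectivity needed is regiochemical (C21 over C8) and is secured by the higher migratory aptitude of the secondary C21 over the primary C8; the benzyl ether, the benzyl ester and the bicarbonate-buffered dioxolane are spectators.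

Step 10
Reactants: 17 benzyl ester/benzyl ether γ-lactone
Product: 18 2-[(2S,3R)-3-({2-[(3R)-3-hydroxybutyl]-1,3-dioxolan-2-yl}methyl)-5-oxooxolan-2-yl]acetic acid
Conditions: H2 (1 atm), Pd(OH)2/C, EtOAc, rt
Reagents that add atoms: none
Why: Catalytic hydrogenolysis cleaves the benzyl ester and the benzyl ether in one neutral operation, leaving the dioxolane, the γ-lactone and the three stereocentres untouched.

Step 11
Reactants: 18 seco acid
Product: 20 ketal-protected bicyclic macrolactone (2R,7R,21S), via mixed anhydride 19 (not isolated)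
Conditions: MNBA, DMAP, CH2Cl2, rt, slow addition of 18 (high dilution)
Reagents that add atoms: 2-methyl-6-nitrobenzoic anhydride, Cc1cccc([N+](=O)[O-])c1C(=O)OC(=O)c1c(C)cccc1[N+](=O)[O-] (its acyl group stays only in 19)
Why: Shiina macrolactonisation: the mixed anhydride is passed through the acyl-pyridinium ion and trapped by the C2 hydroxyl at room temperature to close the ten-membered ring (O24–C23), with retention at C2 because the C2–O bond is not broken.

Step 12
Reactants: 1 (R)-γ-valerolactone; 21 ethynyltrimethylsilane
Product: 23 (6R)-6-hydroxy-1-(trimethylsilyl)hept-1-yn-3-one, via lithium lactolate 22 (not isolated)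
Conditions: 21, n-BuLi, THF, −78 °C; then 1, −78 °C; sat. NH4Cl
Reagents that add atoms: n-butyllithium, [Li]CCCC (its lithium stays only in 22)
Why: The lithium acetylide adds once to the lactone carbonyl (C17–C11 bond) because the tetrahedral lactolate is stable at −78 °C and opens to the ynone only on protonation (acylation of an acetylide by a lactone); C13 is not involved.

Step 13
Reactants: 23 (6R)-6-hydroxy-1-(trimethylsilyl)hept-1-yn-3-one
Product: 24 (3S,6R)-1-(trimethylsilyl)hept-1-yne-3,6-diol
Conditions: Ru[(S,S)-TsDPEN](p-cymene) (1 mol%), i-PrOH, rt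
Reagents that add atoms: none
Why: Noyori asymmetric transfer hydrogenation of an alkynyl ketone, in which the alkynyl group takes the place of the aryl group in the bifunctional Ru–H/N–H transition state, so the (S,S) catalyst should give the (3S) propargylic alcohol and set C17 under catalyst control.

Step 14
Reactants: 24 (3S,6R)-1-(trimethylsilyl)hept-1-yne-3,6-diol
Product: 25 (3S,6R)-hept-1-yne-3,6-diol
Conditions: K2CO3 (cat.), MeOH, rt
Reagents that add atoms: none
Why: Carbonate-catalysed methanolysis of the alkynyl C–Si bond (protodesilylation) frees the terminal alkyne without touching the carbinol centres.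

Step 15
Reactants: 25 (3S,6R)-hept-1-yne-3,6-diol
Product: 26 (3S,6R)-hept-1-ene-3,6-diol
Conditions: H2 (1 atm), Lindlar catalyst, quinoline, EtOAc, rt
Reagents that add atoms: none
Why: Lindlar semihydrogenation of the terminal alkyne stops at the alkene on the poisoned catalyst.

Step 16
Reactants: 26 (3S,6R)-hept-1-ene-3,6-diol
Product: 27 (3aS,5R,7aS)-5-methylhexahydro-2H-furo[3,2-b]pyran-2-one
Conditions: PdCl2 (10 mol%), CuCl2, NaOAc, AcOH, CO (1 atm), rt
Reagents that add atoms: carbon monoxide, [C-]#[O+]
Why: Semmelhack-type Pd(II) oxycarbonylation: 6-exo oxypalladation of the alkene by the C13 hydroxyl (O12–C11), CO insertion (C10–C9) and capture of the acyl–palladium by the allylic C17 hydroxyl (O18–C9) give a γ-lactone that can only be cis-fused, so C11 is set by C17 through a chair-like transition state with the methyl and acetic arms equatorial (2,6-cis), CuCl2 reoxidising Pd(0).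

Step 17
Reactants: 20 ketal-protected bicyclic macrolactone; 27 (3aS,5R,7aS)-5-methylhexahydro-2H-furo[3,2-b]pyran-2-one
Product: 30 C8-acylation adduct (C9 cyclic hemiketal; C8 and C9 uncontrolled), via lithium enolate 28 (not isolated), via lithium lactolate 29 (not isolated)
Conditions: LiHMDS (1.05 equiv), THF, −78 °C; then 27 (1.5 equiv), −78 → −40 °C; sat. NH4Cl
Reagents that add atoms: lithium bis(trimethylsilyl)amide, [Li]N([Si](C)(C)C)[Si](C)(C)C (its lithium stays only in 28 and 29)
Why: Crossed Claisen-type acylation: LiHMDS removes the most acidic proton, at C8 of the γ-lactone (more acidic than C22 of the macrocyclic s-trans ester), and the enolate adds to the lactone carbonyl C9 of 27 to give a lactolate that is stable at low temperature and is protonated to the hemiketal; the centres at C8 and C9 need no control because both become sp2 in step 18.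

Step 18
Reactants: 30 C8-acylation adduct
Product: 32 cordycicadin D, via target C5-ketal 31 (not isolated)
Conditions: TFA, CH2Cl2, H2O (few equiv), 0 °C → rt
Reagents that add atoms: water, O
Why: Acid ionises the C9 hemiketal to the oxocarbenium ion and loss of the C8 proton gives the push–pull enol ether conjugated with the C19 carbonyl (cyclodehydration of a γ-hydroxy β-keto lactone equivalent); reversible protonation at C8 lets the double bond settle in the more stable E geometry (lactone carbonyl away from O18), and the same aqueous acid hydrolyses the dioxolane to the C5 ketone.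

**Compound list**

1 | (R)-γ-valerolactone | C[C@@H]1CCC(=O)O1 | starting material
2 | (4R)-4-(benzyloxy)pentanoic acid | C[C@H](CCC(=O)O)OCc1ccccc1 | intermediate
3 | 1-[(4R)-4-(benzyloxy)pentanoyl]imidazole | C[C@H](CCC(=O)n1ccnc1)OCc1ccccc1 | intermediate
4 | (4R)-4-(benzyloxy)-N-methoxy-N-methylpentanamide | C[C@H](CCC(=O)N(C)OC)OCc1ccccc1 | intermediate
5 | allylmagnesium bromide | C=CC[Mg]Br | starting material
6 | bromomagnesium alkoxide of the tetrahedral adduct of 4 and 5 (N-methoxy chelate) | C=CCC(O[Mg]Br)(CC[C@@H](C)OCc1ccccc1)N(C)OC | intermediate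
7 | (7R)-7-(benzyloxy)oct-1-en-4-one | C=CCC(=O)CC[C@@H](C)OCc1ccccc1 | intermediate
8 | 2-allyl-2-[(3R)-3-(benzyloxy)butyl]-1,3-dioxolane | C=CCC1(CC[C@@H](C)OCc2ccccc2)OCCO1 | intermediate
9 | trichloroacetyl chloride | ClC(=O)C(Cl)(Cl)Cl | starting material
10 | 3-({2-[(3R)-3-(benzyloxy)butyl]-1,3-dioxolan-2-yl}methyl)-2,2-dichlorocyclobutan-1-one, both configurations at the ring CH | O=C1CC(CC2(CC[C@@H](C)OCc3ccccc3)OCCO2)C1(Cl)Cl | intermediate
11 | 3-({2-[(3R)-3-(benzyloxy)butyl]-1,3-dioxolan-2-yl}methyl)cyclobutan-1-one | O=C1CC(CC2(CC[C@@H](C)OCc3ccccc3)OCCO2)C1 | intermediate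
12 | trimethylsilyl enol ether of 11, ring carbon C7 configured as in the target | C[Si](C)(C)OC1=C[C@H](CC2(CC[C@@H](C)OCc3ccccc3)OCCO2)C1 | intermediate
13 | benzyl bromoacetate | BrCC(=O)OCc1ccccc1 | starting material
14 | lithium enolate corresponding to 12 | [Li]OC1=C[C@H](CC2(CC[C@@H](C)OCc3ccccc3)OCCO2)C1 | intermediate
15 | benzyl 2-[trans-2-({2-[(3R)-3-(benzyloxy)butyl]-1,3-dioxolan-2-yl}methyl)-4-oxocyclobutyl]acetate, C7 and C21 configured as in the target | O=C1C[C@@H](CC2(CC[C@@H](C)OCc3ccccc3)OCCO2)[C@@H]1CC(=O)OCc4ccccc4 | intermediate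
16 | Criegee adduct of 15 with mCPBA at C19 (hydroxy perester) | OC1(OOC(=O)c2cccc(Cl)c2)C[C@@H](CC3(CC[C@@H](C)OCc4ccccc4)OCCO3)[C@@H]1CC(=O)OCc5ccccc5 | intermediate
17 | benzyl 2-[(2S,3R)-3-({2-[(3R)-3-(benzyloxy)butyl]-1,3-dioxolan-2-yl}methyl)-5-oxooxolan-2-yl]acetate | O=C1C[C@@H](CC2(CC[C@@H](C)OCc3ccccc3)OCCO2)[C@H](CC(=O)OCc4ccccc4)O1 | intermediate
18 | 2-[(2S,3R)-3-({2-[(3R)-3-hydroxybutyl]-1,3-dioxolan-2-yl}methyl)-5-oxooxolan-2-yl]acetic acid | O=C1C[C@@H](CC2(CC[C@@H](C)O)OCCO2)[C@H](CC(=O)O)O1 | intermediate
19 | mixed anhydride of 18 with 2-methyl-6-nitrobenzoic acid | O=C1C[C@@H](CC2(CC[C@@H](C)O)OCCO2)[C@H](CC(=O)OC(=O)c3c(C)cccc3[N+](=O)[O-])O1 | intermediate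
20 | ten-membered lactone (O24–C23) trans-fused at C7/C21 to the γ-butyrolactone, C5 as ethylene ketal; 2R,7R,21S in target locants | C[C@@H]1CCC2(OCCO2)C[C@@H]3CC(=O)O[C@H]3CC(=O)O1 | intermediate
21 | ethynyltrimethylsilane | C#C[Si](C)(C)C | starting material
22 | lithium (5R)-5-methyl-2-[(trimethylsilyl)ethynyl]oxolan-2-olate | [Li]OC1(C#C[Si](C)(C)C)CC[C@@H](C)O1 | intermediate
23 | (6R)-6-hydroxy-1-(trimethylsilyl)hept-1-yn-3-one | C[C@@H](O)CCC(=O)C#C[Si](C)(C)C | intermediate
24 | (3S,6R)-1-(trimethylsilyl)hept-1-yne-3,6-diol | C[C@@H](O)CC[C@H](O)C#C[Si](C)(C)C | intermediate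
25 | (3S,6R)-hept-1-yne-3,6-diol | C[C@@H](O)CC[C@H](O)C#C | intermediate
26 | (3S,6R)-hept-1-ene-3,6-diol | C[C@@H](O)CC[C@H](O)C=C | intermediate
27 | (3aS,5R,7aS)-5-methylhexahydro-2H-furo[3,2-b]pyran-2-one | O=C1C[C@@H]2O[C@H](C)CC[C@@H]2O1 | intermediate
28 | lithium enolate of 20 (C8=C19–OLi) | C[C@@H]1CCC2(OCCO2)C[C@@H]3C=C(O[Li])O[C@H]3CC(=O)O1 | intermediate
29 | lithium lactolate from addition of 28 to C9 of 27 | C[C@@H]1CCC2(OCCO2)C[C@@H]3C(C4(O[Li])C[C@@H]5O[C@H](C)CC[C@@H]5O4)C(=O)O[C@H]3CC(=O)O1 | intermediate
30 | 20 bearing at C8 the 2-hydroxy-5-methylhexahydrofuro[3,2-b]pyran-2-yl group (C9 hemiketal; C8 and C9 as mixtures; bicycle 3aS,5R,7aS) | C[C@@H]1CCC2(OCCO2)C[C@@H]3C(C4(O)C[C@@H]5O[C@H](C)CC[C@@H]5O4)C(=O)O[C@H]3CC(=O)O1 | intermediate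
31 | cordycicadin D C5 ethylene ketal (E at C8=C9) | C[C@@H]1CCC2(OCCO2)C[C@@H]3/C(=C4/C[C@@H]5O[C@H](C)CC[C@@H]5O4)C(=O)O[C@H]3CC(=O)O1 | intermediate
32 | cordycicadin D | C[C@@H]1CCC(=O)C[C@@H]2/C(=C3/C[C@@H]4O[C@H](C)CC[C@@H]4O3)C(=O)O[C@H]2CC(=O)O1 | target

**Step count and risks**

Total step count: 18. Longest linear sequence: 13 (steps 1–11, 17, 18); the five steps to lactone 27 (12–16) run in parallel.

Steps most likely to fail:

Step 17. Proton transfer from 27 to enolate 28 (followed by retro-oxa-Michael opening of the pyran), enolisation at C22 with β-elimination of the lactone oxygen O20, or slow addition to the lactone carbonyl may all starve the C8–C9 bond formation. The fallback replaces the acylation by an aldol addition and an oxidation. It sets out from 27: aminolysis with Me2AlN(OMe)Me gives the hydroxy Weinreb amide F1, which is silylated at once (TBSOTf, 2,6-lutidine) to the silyl ether F2 and reduced with DIBAL-H at −78 °C to the aldehyde F3. Enolate 28, made from 20 as in step 17, adds to this far more electrophilic partner to give the aldol F4, Dess–Martin periodinane oxidises it to the β-keto lactone F5, and HF·pyridine removes the silyl group, whereupon the C17 hydroxyl closes onto the C9 ketone and the route is rejoined at 30, step 18 following unchanged.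

Step 11. Closure of the ten-membered ring may lose out to oligomerisation, and the activated C23 acyl group carries the lactone oxygen O20 in its β-position, so base-induced elimination can open the γ-lactone. The fallback closes the macrocycle before the oxygen is inserted. It sets out from 15: hydrogenolysis as in step 10 gives the cyclobutanone hydroxy acid F6, MNBA/DMAP converts it through the mixed anhydride F7 into the macrocyclic cyclobutanone lactone F8, in which the activated acid has no β-leaving group, and mCPBA oxidation through the Criegee adduct F9, governed by the same migration rule as step 9, comes back to the route at 20.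

Step 8. Proton exchange between the product ketone and enolate 14, polyalkylation and aldol self-condensation of the strained ketone may erode the alkylation and its trans selectivity. The fallback forms the C21–C22 bond by a radical instead of an anionic process. It sets out from 12 and 13, which are irradiated (blue LED) with fac-Ir(ppy)3 in DMF: the electrophilic benzyloxycarbonylmethyl radical adds to the enol ether carbon anti to the side chain, the α-silyloxy radical is oxidised and desilylated, and the route is rejoined directly at 15 with no basic enolate ever present; no compound outside the list is made (F0).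

**Further compounds**

F1 | step 17 | 2-[(2S,3S,6R)-3-hydroxy-6-methyloxan-2-yl]-N-methoxy-N-methylacetamide | CON(C)C(=O)C[C@@H]1O[C@H](C)CC[C@@H]1O
F2 | step 17 | 2-[(2S,3S,6R)-3-{[tert-butyl(dimethyl)silyl]oxy}-6-methyloxan-2-yl]-N-methoxy-N-methylacetamide | CON(C)C(=O)C[C@@H]1O[C@H](C)CC[C@@H]1O[Si](C)(C)C(C)(C)C
F3 | step 17 | 2-[(2S,3S,6R)-3-{[tert-butyl(dimethyl)silyl]oxy}-6-methyloxan-2-yl]acetaldehyde | O=CC[C@@H]1O[C@H](C)CC[C@@H]1O[Si](C)(C)C(C)(C)C
F4 | step 17 | aldol adduct of 28 and F3 (C8 and C9 as mixtures) | C[C@@H]1CCC2(OCCO2)C[C@@H]3C(C(O)C[C@@H]4O[C@H](C)CC[C@@H]4O[Si](C)(C)C(C)(C)C)C(=O)O[C@H]3CC(=O)O1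
F5 | step 17 | C9 ketone from F4 (silyl-protected β-keto lactone) | C[C@@H]1CCC2(OCCO2)C[C@@H]3C(C(=O)C[C@@H]4O[C@H](C)CC[C@@H]4O[Si](C)(C)C(C)(C)C)C(=O)O[C@H]3CC(=O)O1
F6 | step 11 | 2-[trans-2-({2-[(3R)-3-hydroxybutyl]-1,3-dioxolan-2-yl}methyl)-4-oxocyclobutyl]acetic acid, C7 and C21 as in 15 | O=C1C[C@@H](CC2(CC[C@@H](C)O)OCCO2)[C@@H]1CC(=O)O
F7 | step 11 | mixed anhydride of F6 with 2-methyl-6-nitrobenzoic acid | O=C1C[C@@H](CC2(CC[C@@H](C)O)OCCO2)[C@@H]1CC(=O)OC(=O)c3c(C)cccc3[N+](=O)[O-]
F8 | step 11 | ten-membered lactone trans-fused to the cyclobutanone (C19 ketone, no O20), C5 as ethylene ketal | C[C@@H]1CCC2(OCCO2)C[C@@H]3CC(=O)[C@H]3CC(=O)O1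
F9 | step 11 | Criegee adduct of F8 with mCPBA at C19 | C[C@@H]1CCC2(OCCO2)C[C@@H]3CC(O)(OOC(=O)c4cccc(Cl)c4)[C@H]3CC(=O)O1
F0 | step 8 | none | none
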